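## Structural features

The target is a daucane-type diester: a trans-fused bicyclo[5.3.0]decene in which cyclopentane ring A and cycloheptene ring B share the C1–C5 bond. Locants used throughout: ring A is C1 (quaternary, methyl), C2, C3, C4 (tertiary carbinol carrying the isopropyl group) and C5 (methine); ring B is C1, C5, C6 (4-hydroxybenzoyloxy), C7=C8 (methyl on C8), C9 (acetoxy) and C10. Four of the five stereocentres are contiguous (C1, C5 and C4 on ring A, then C6). The C1 methyl is trans to H5, the C4 oxygen lies on the same side of ring A as C6, and the C6 oxygen is anti to the C4 oxygen; the fifth centre, C9, sits across the trisubstituted alkene with its oxygen cis to that on C6. Both esters are allylic and different, the benzoate carries a free phenol, and the C4 hydroxyl is β to C6, so any C6 ketone intermediate is open to retro-aldol cleavage, β-elimination and C5 epimerisation in base. The real difficulty is the crowded C1–C5–C4 array (quaternary carbon, ring-fusion methine, fully substituted carbinol) and its relation to C6, not the oxygenation of ring B as such. The key step uses the fact that C5–C6–C7, with C6 as a carbonyl carbon, is an oxyallyl cation and that C1=C10–C9=C8 is a 1,3-diene already bearing both methyl groups, the two joined by the C2–C3–C4 chain. One (4+3) cycloaddition then forms C1–C5 and C7–C8 and closes ring A and ring B together from an open chain whose single stereocentre is C4.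

## Logic of the disconnections

**28 ⇒ 27 ⇒ 22 + 25 (C6–O acyl bond; phenol O–Si).** The aryl ester is the most labile bond and both halves are simple, so it is cut first; the phenol is masked as a silyl ether because buffered fluoride removes it without touching either ester. This removes the aroyl unit and leaves diol monoacetate 22. The forward acylation must reach the hindered secondary C6 hydroxyl, ignore the tertiary C4 hydroxyl, and leave the C6–O bond intact. 25 comes from 23 in one operation.

**22 ⇒ 21 ⇒ 20 (C6–H bond; O–Si at C4).** C6 goes back to a carbonyl because that is the oxidation state the cycloaddition delivers. An external hydride should approach the C6 carbonyl from the face of H5, away from C1 and its methyl group, and give the wrong epimer. The silyl group is therefore removed first, so that the C4 hydroxyl, which lies on the C1 side of the carbonyl plane, can carry the hydride in and give the 1,3-anti diol. The gain is one stereocentre, and the C4 oxygen becomes a control element. The demand is that the tertiary hydroxyl binds boron and that β-hydroxy ketone 21 never meets base.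

**20 ⇒ 18 (C7=C8 π bond).** The enone is cut back to the saturated ketone because C8 leaves the cycloaddition as an sp3 carbon. C5 has no β-hydrogen on either side (C1 and C4 are fully substituted), so dehydrogenation can only go to C7=C8. The demand is enolisation toward C7 and an oxidation that tolerates the acetate that becomes allylic.

**18 ⇒ 17 ⇒ 16 ⇒ 14 (C9–O bond, with redox adjustment at C6).** The C9=C10 alkene left by the diene is the only handle for the C9 oxygen. Hydroboration should put boron on the alkene carbon remote from quaternary C1 and on the face opposite the C1 methyl. A boron hydride cannot spare the C6 ketone, so its reduction is accepted; the ketone is regenerated after the C9 hydroxyl has been capped as the acetate the target needs anyway. The gain is the C9 stereocentre and the acetate. The demands are regio- and face-selective hydroboration and discrimination of two secondary alcohols.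

**14 ⇒ 12 (C1–C5 and C7–C8).** This is the strategic cut. Two rings and three stereocentres are exchanged for an open chain holding all fifteen skeletal carbons and one stereocentre. The forward step must ionise a primary α-chloro ketone through the enol on the C5 side, keep the tether cis to the oxyallyl oxygen, pass through the extended transition state for the trans fusion, and let C4 choose the cation face. The alkene at C1 must be E, because the Z isomer can only reach a cis fusion.

**12 ⇒ 9 + 10 (C6–C7).** The chloromethyl ketone is made last, from an ester. An ester survives the diene construction, whereas a chlorohydrin would close to an epoxide under any olefination base and an aldehyde would have to be told apart from the methyl ketone by the carbenoid. The gain is one carbon and no oxidation step. The demand is a single addition.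

**9 ⇒ 7 + 8 (C9–C10); 7 ⇒ 5 (C1–CH3 and C10–I); 5 ⇒ 4 ⇒ 3 (C1≡C10 from the acetyl group).** Olefination of the methyl ketone with an allylic phosphorus reagent cannot control the geometry at C1=C10 (methyl versus CH2 on C1). The diene is therefore cut at its central σ bond into two alkenyl partners that couple with retention. The trisubstituted partner 7 comes from syn addition of methyl and aluminium across terminal alkyne 5, which is made from the acetyl group of 3 through enol triflate 4. The former acetyl methyl carbon becomes C10, and the C1 methyl is delivered by the aluminium reagent. The gain is geometric certainty at the price of three operations. The demand is that the ester survives amide base and the aluminium reagent.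

**3 ⇒ 2 ⇒ 1 (reconnection C1=C6; O–Si).** Joining ketone carbon C1 and ester carbon C6 of 3 as an alkene gives a cyclohexene whose ring is C1–C6 and whose only stereocentre is C4. The S descriptor of 1 and the R descriptor of C4 in 28 denote the same arrangement in space, because the priorities of the carbon substituents change along the way. The tertiary hydroxyl must be protected before cleavage (it would otherwise close onto the ketone as a hemiketal), and the two termini must emerge differentiated as ketone and ester.

## Other disconnections considered

**Alternative 1:** The cut is C7–C8 and C8–C9, a one-carbon insertion of C8 with its methyl into a six-membered enol ether. In the forward step a chloro(methyl)carbenoid adds to the enol ether alkene of arene-derived 1,4-diene A1, and the alkoxy-chlorocyclopropane opens with loss of chloride to enone A2.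
- In its favour: a cheap aromatic precursor, good chemoselectivity (the enol ether is far more nucleophilic than the tetrasubstituted alkene), and a regiochemically secure opening.
- Better than the chosen plan on one point: A2 has the C8 methyl, the C7=C8 alkene and an oxygen at C9 in their final positions, where the chosen plan spends five operations (steps 9–13) on the same pattern.
- Against it: A2 lacks the C1 methyl, the isopropyl group and the C6 oxygen, and C1 and C5 are sp2. The quaternary C1 and the trans H5 would have to be made on a tetrasubstituted alkene, for example by conjugate methylation after isomerisation into a cross-conjugated dienone, where C7 competes as acceptor. The only stereocentre is a secondary silyloxy carbon that must relay to four new centres.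
- Comparison: on structure it solves ring B functionality and leaves the congested ring A array, whereas the chosen plan does the reverse. On mechanism both rely on oxygen-stabilised cations; the ring expansion creates no stereocentre, the (4+3) creates three under control that is less certain. On step economy A2 is reached in fewer steps than 14, but more work remains after A2 than after 14.

**Alternative 2:** The cut is the C6–O and C9–O bonds together. In the forward step photosensitised oxygen adds across the ring B diene of A3 (C6=C7–C8=C9) to give endoperoxide A4, and O–O reduction would give the cis-1,4-diol.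
- In its favour, and better than the chosen plan: both oxygens arrive cis in one suprafacial event with the alkene left at C7=C8, and approach anti to the C1 methyl would set C6 and C9 together. The chosen plan controls these two centres in two separate, independently uncertain steps (9 and 14).
- Equal to the chosen plan: the two allylic alcohols still have to be told apart for acetate and benzoate.
- Against it: it is an end game. A3 already contains the quaternary C1, the C4 carbinol and the trans fusion, so every hard problem stays upstream. Ene pathways at the C8 methyl and at C10 compete, and a peroxide must be handled.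
- Comparison: on structure it addresses only the heteroatoms of ring B. The two plans cannot simply be joined, because 14 carries its carbonyl at C6 and its alkene at C9=C10 and would need an alkene transposition to reach A3. On step economy it is shorter at the end and offers nothing at the start.

**Alternative 3:** The cut is C1–C10 and C5–C6 on a cyclopentenone. In the forward step copper-catalysed conjugate transfer of a vinyl group from aluminium to C1 of A5, under a chiral carbene ligand, is followed by aldol trapping of the aluminium enolate at C5 with iodoenal A6 to give A7.
- Better than the chosen plan: absolute configuration comes from a catalyst, so either enantiomer is accessible and no pool material of fixed purity is needed. The C6 carbinol and the C7=C8 alkene with its methyl arrive in place, so no redox shuffle at C6–C8 is needed.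
- Equal or better: the C1/C5 trans relation comes from enolate trapping anti to the new vinyl group, a dependable bias, where the (4+3) has to choose between two transition-state shapes.
- Against it: no ring closes. Ring B still needs the C8–C9 bond, for example by metal-mediated addition of the vinyl iodide to an aldehyde grown from the vinyl group, which sets C9 inside a forming seven-membered ring. The isopropyl group must add to the C4 ketone of a β-oxygenated system prone to retro-aldol, with the correct face. β-Substituted cyclopentenones are the least willing acceptors for quaternary-centre formation, and C6 aldol diastereoselectivity is open.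
- Comparison: on structure it builds on ring A and makes C4 late, whereas the chosen plan buys C4 and uses it for control. On mechanism it is catalyst control against substrate control. On step economy its key step makes two bonds and no ring against two bonds and two rings; the overall lengths could be similar, and it could be shorter after its key step if the ring closure behaves.

Key step: step 8

Assumption: 1 is used as the commercial (S)-(+)-enantiomer; C4 is not touched in any step, so the enantiomeric purity of 28 equals that of 1, and material of modest purity would have to be upgraded before step 1.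

## Route

Step 1
Reactants: 1 (S)-terpinen-4-ol
Product: 2 triethyl{[(1S)-4-methyl-1-(propan-2-yl)cyclohex-3-en-1-yl]oxy}silane
Conditions: TESOTf, 2,6-lutidine, CH2Cl2, 0 → 25 °C
Reagents that add atoms: triethylsilyl trifluoromethanesulfonate, CC[Si](CC)(CC)OS(=O)(=O)C(F)(F)F
Why: A silyl triflate with a hindered pyridine base silylates even this hindered tertiary alcohol (silyl ether formation); C4 is not involved, so its configuration is kept.

Step 2
Reactants: 2 triethyl{[(1S)-4-methyl-1-(propan-2-yl)cyclohex-3-en-1-yl]oxy}silane
Product: 3 methyl (3S)-6-oxo-3-(propan-2-yl)-3-[(triethylsilyl)oxy]heptanoate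
Conditions: O3, NaOH, MeOH/CH2Cl2, −78 °C
Reagents that add atoms: ozone, [O-][O+]=O; methanol, CO
Why: Ozonolysis in cold methanolic base turns the CH terminus of the trisubstituted alkene directly into the methyl ester while the methyl-bearing carbon emerges as the ketone, so the termini are differentiated in one operation whichever way the primary ozonide fragments. The tertiary silyl ether tolerates cold methanolic NaOH.

Step 3
Reactants: 3 methyl (3S)-6-oxo-3-(propan-2-yl)-3-[(triethylsilyl)oxy]heptanoate
Product: 4 methyl (3S)-3-(propan-2-yl)-3-[(triethylsilyl)oxy]-6-{[(trifluoromethyl)sulfonyl]oxy}hept-6-enoate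
Conditions: KN(SiMe3)2, THF, −78 °C; PhNTf2, −78 → −20 °C
Reagents that add atoms: N-phenylbis(trifluoromethanesulfonimide), O=S(=O)(N(c1ccccc1)S(=O)(=O)C(F)(F)F)C(F)(F)F
Why: Kinetic deprotonation of a methyl ketone by a hindered potassium amide occurs at the methyl group and much faster than at the neopentyl-type ester α-position; O-sulfonylation of the enolate gives the terminal enol triflate.

Step 4
Reactants: 4 methyl (3S)-3-(propan-2-yl)-3-[(triethylsilyl)oxy]-6-{[(trifluoromethyl)sulfonyl]oxy}hept-6-enoate
Product: 5 methyl (3S)-3-(propan-2-yl)-3-[(triethylsilyl)oxy]hept-6-ynoate
Conditions: LiN(i-Pr)2 (2.5 equiv), THF, −78 °C; AcOH, −78 °C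
Reagents that add atoms: none
Why: Base-induced E2 loss of triflate from a 1-alken-2-yl triflate is a standard route to terminal alkynes. The ester enolate formed alongside should persist at −78 °C and be reprotonated by the cold quench rather than expel the β-silyloxy group.

Step 5
Reactants: 5 methyl (3S)-3-(propan-2-yl)-3-[(triethylsilyl)oxy]hept-6-ynoate
Product: 7 methyl (3S,6E)-7-iodo-6-methyl-3-(propan-2-yl)-3-[(triethylsilyl)oxy]hept-6-enoate, via alkenylalane 6 (not isolated)
Conditions: AlMe3, (C5H5)2ZrCl2 (20 mol %), H2O (1.5 equiv), CH2Cl2, −20 °C; I2, THF, −20 → 0 °C
Reagents that add atoms: trimethylaluminium, C[Al](C)C; iodine, II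
Why: Zirconium-catalysed carboalumination (Negishi) adds methyl and aluminium syn across the terminal alkyne with aluminium on the terminal carbon, and iodinolysis with retention fixes the E geometry of the future C1=C10 alkene. The water-accelerated variant is fast at low temperature, which should spare the hindered methyl ester.

Step 6
Reactants: 7 methyl (3S,6E)-7-iodo-6-methyl-3-(propan-2-yl)-3-[(triethylsilyl)oxy]hept-6-enoate; 8 4,4,5,5-tetramethyl-2-[(1E)-prop-1-en-1-yl]-1,3,2-dioxaborolane
Product: 9 methyl (3S,6E,8E)-6-methyl-3-(propan-2-yl)-3-[(triethylsilyl)oxy]deca-6,8-dienoate
Conditions: Pd(PPh3)4 (5 mol %), K3PO4, THF/H2O, 50 °C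
Reagents that add atoms: (E)-prop-1-enylboronic acid pinacol ester 8, C/C=C/B1OC(C)(C)C(C)(C)O1
Why: Suzuki–Miyaura coupling of an alkenyl iodide with an alkenylboronate proceeds with retention at both partners, so the E,E diene follows from the geometry of 7 and 8.

Step 7
Reactants: 9 methyl (3S,6E,8E)-6-methyl-3-(propan-2-yl)-3-[(triethylsilyl)oxy]deca-6,8-dienoate; 10 chloroiodomethane
Product: 12 (4S,7E,9E)-1-chloro-7-methyl-4-(propan-2-yl)-4-[(triethylsilyl)oxy]undeca-7,9-dien-2-one, via lithium hemiketal 11 (not isolated)
Conditions: ClCH2I, MeLi·LiBr, THF, −78 °C; AcOH, −78 °C
Reagents that add atoms: chloroiodomethane 10, ClCI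
Why: Chloromethyllithium formed by iodine–lithium exchange in the presence of the ester adds once, because the tetrahedral lithium hemiketal is stable at −78 °C and collapses to the chloromethyl ketone only on the acidic quench (carbenoid homologation of an ester). The diene and the silyl ether are inert at this temperature.

Step 8
Reactants: 12 (4S,7E,9E)-1-chloro-7-methyl-4-(propan-2-yl)-4-[(triethylsilyl)oxy]undeca-7,9-dien-2-one
Product: 14 trans-fused bicyclic ketone (C6 ketone; C9=C10 alkene; C1 methyl trans to H5; C4 triethylsilyloxy cis to C6; C8 methyl cis to H5), via oxyallyl cation 13 (not isolated)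
Conditions: Na2CO3, (CF3)2CHOH, 0.01 M, 25 °C
Reagents that add atoms: none
Why: Carbonate in hexafluoroisopropanol should enolise 12 reversibly on both sides of the carbonyl, and only the enol on the C5 side can lose the allylic chloride from C7, giving oxyallyl cation 13 with the tether cis to oxygen. The closest known reaction type is the (4+3) cycloaddition of oxyallyl cations generated from α-halo ketones by mild base in fluorinated alcohols or ethereal LiClO4, including intramolecular cases with a diene or furan on a three-atom tether. The cation adds across the s-cis diene, in concert or by C7–C8 bonding first and collapse of the resulting tertiary allyl cation onto C5. Ring A closes as a five-membered ring through the C1–C5 bond over the C2–C3–C4 tether with both π systems exocyclic to it, and ring B is the seven-membered ring assembled from the three cation carbons and the four diene carbons. C1 and C5 are set together by the shape of the transition state: with the E alkene at C1 and the tether cis to the oxyallyl oxygen, the extended arrangement gives the trans fusion and the compact one the cis fusion. The configuration of C5 relative to C4 is controlled by the C4 stereocentre, since the tether must lie over one face of the cation and the larger isopropyl group should then take the position remote from C6, leaving the silyloxy group next to the carbonyl. C8 follows from suprafacial addition to the E,E diene and is erased in step 12. The step needs ionisation to outrun substitution at the primary chloride, for which the non-nucleophilic base, the poorly nucleophilic solvent and high dilution are chosen, and it needs C4 to discriminate the two faces, which is the untested element.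

Step 9
Reactants: 14 trans-fused bicyclic ketone
Product: 16 C6,C9-diol (C9 hydroxyl cis to H5; C6 hydroxyl expected cis to the C1 methyl and immaterial), via organoborane 15 (not isolated)
Conditions: BH3·THF, THF, 0 → 25 °C; NaOH, H2O2, 0 °C
Reagents that add atoms: hydrogen peroxide, OO
Why: Borane reduces the C6 ketone and hydroborates the cis-disubstituted C9=C10 alkene. Boron should go to C9, away from quaternary C1, and to the face opposite the pseudo-axial C1 methyl, and oxidation with retention then gives the C9 alcohol cis to H5. The C6 carbinol configuration does not matter because step 11 removes it.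

Step 10
Reactants: 16 C6,C9-diol
Product: 17 C9 monoacetate of 16
Conditions: Ac2O, pyridine, DMAP (cat.), CH2Cl2, −20 → 0 °C
Reagents that add atoms: acetic anhydride, CC(=O)OC(C)=O
Why: Acylation should discriminate the two secondary alcohols on steric grounds: the C9 hydroxyl is flanked by CH2 and CH(CH3), the C6 hydroxyl by C5, which lies between two fully substituted carbons.

Step 11
Reactants: 17 C9 monoacetate
Product: 18 C6 ketone carrying the C9 acetate (C8 still sp3)
Conditions: Dess–Martin periodinane, NaHCO3, CH2Cl2, 25 °C
Reagents that add atoms: none
Why: Dess–Martin oxidation converts hindered secondary alcohols under buffered, near-neutral conditions that leave the acetate, the silyl ether and the C5 configuration alone.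

Step 12
Reactants: 18 C6 ketone carrying the C9 acetate
Product: 20 enone (C6 ketone; C7=C8; C9 acetate; C4 triethylsilyl ether), via trimethylsilyl enol ether 19 (not isolated)
Conditions: TMSOTf, Et3N, CH2Cl2, 0 °C; Pd(OAc)2, MeCN, 25 °C
Reagents that add atoms: none
Why: Soft enolisation should go toward C7, because C5 lies between two quaternary carbons. Saegusa–Ito oxidation of the silyl enol ether then places the alkene at C7=C8 by β-hydride loss from C8; no β-hydrogen exists on the C5 side, so no regioisomeric enone can form, and the C8 stereocentre disappears.

Step 13
Reactants: 20 enone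
Product: 21 hydroxy enone (20 with the free C4 hydroxyl)
Conditions: HF·pyridine, pyridine, THF, 0 → 25 °C
Reagents that add atoms: none
Why: Buffered hydrogen fluoride cleaves the tertiary triethylsilyl ether under non-basic conditions, which avoids retro-aldol cleavage of the β-hydroxy ketone and leaves the acetate in place.

Step 14
Reactants: 21 hydroxy enone
Product: 22 C4,C6-diol C9-acetate (C6 hydroxyl anti to the C4 hydroxyl, on the ring B face of H5 and of the C9 acetate)
Conditions: Me4NBH(OAc)3, MeCN/AcOH, −20 → 0 °C
Reagents that add atoms: none
Why: In the Evans–Saksena reduction the C4 hydroxyl exchanges onto boron and delivers hydride to the C6 carbonyl through a six-membered transition state, giving the 1,3-anti diol. This is attack from the C1 side of the carbonyl, the face an external hydride should avoid, so the C6 centre is set by the C4 oxygen and not by the angular methyl.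

Step 15
Reactants: 23 4-hydroxybenzoic acid
Product: 25 4-[(tert-butyldimethylsilyl)oxy]benzoic acid, via bis-silyl derivative 24 (not isolated)
Conditions: TBSCl, imidazole, DMF, 25 °C; AcOH/THF/H2O, 25 °C
Reagents that add atoms: tert-butyl(chloro)dimethylsilane, CC(C)(C)[Si](C)(C)Cl
Why: Both acidic sites are silylated, and the silyl ester is far more labile than the aryl silyl ether, so mild aqueous acid returns the carboxylic acid with the phenol still protected.

Step 16
Reactants: 22 C4,C6-diol C9-acetate; 25 4-[(tert-butyldimethylsilyl)oxy]benzoic acid
Product: 27 silyl-protected diester (C6 4-silyloxybenzoate; C9 acetate; free C4 hydroxyl), via mixed anhydride 26 (not isolated)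
Conditions: 2,4,6-Cl3C6H2COCl, Et3N, THF, 25 °C; 22, DMAP, toluene, 25 → 40 °C
Reagents that add atoms: 4-[(tert-butyldimethylsilyl)oxy]benzoic acid 25, CC(C)(C)[Si](C)(C)Oc1ccc(cc1)C(O)=O
Why: Yamaguchi esterification through the mixed anhydride and the acylpyridinium ion acylates hindered secondary alcohols. The tertiary C4 hydroxyl does not compete, and the C6 configuration is retained because the C6–O bond is not broken.

Step 17
Reactants: 27 silyl-protected diester
Product: 28 target, (3R,3aS,4S,7S,8aR)-7-(acetyloxy)-3-hydroxy-6,8a-dimethyl-3-(propan-2-yl)-1,2,3,3a,4,7,8,8a-octahydroazulen-4-yl 4-hydroxybenzoate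
Conditions: Bu4NF, AcOH, THF, 0 °C
Reagents that add atoms: none
Why: Fluoride cleaves an aryl silyl ether much faster than it touches an ester, and buffering with acetic acid keeps the liberated phenoxide from promoting acyl transfer or elimination.

## Compound list

1 | (S)-terpinen-4-ol, (1S)-4-methyl-1-(propan-2-yl)cyclohex-3-en-1-ol | CC1=CC[C@](O)(C(C)C)CC1 | starting material
2 | triethyl{[(1S)-4-methyl-1-(propan-2-yl)cyclohex-3-en-1-yl]oxy}silane | CC1=CC[C@](O[Si](CC)(CC)CC)(C(C)C)CC1 | intermediate
3 | methyl (3S)-6-oxo-3-(propan-2-yl)-3-[(triethylsilyl)oxy]heptanoate | COC(=O)C[C@](O[Si](CC)(CC)CC)(C(C)C)CCC(C)=O | intermediate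
4 | methyl (3S)-3-(propan-2-yl)-3-[(triethylsilyl)oxy]-6-{[(trifluoromethyl)sulfonyl]oxy}hept-6-enoate | COC(=O)C[C@](O[Si](CC)(CC)CC)(C(C)C)CCC(=C)OS(=O)(=O)C(F)(F)F | intermediate
5 | methyl (3S)-3-(propan-2-yl)-3-[(triethylsilyl)oxy]hept-6-ynoate | COC(=O)C[C@](O[Si](CC)(CC)CC)(C(C)C)CCC#C | intermediate
6 | alkenylalane, methyl (3S,6E)-7-(dimethylalumanyl)-6-methyl-3-(propan-2-yl)-3-[(triethylsilyl)oxy]hept-6-enoate | COC(=O)C[C@](O[Si](CC)(CC)CC)(C(C)C)CC/C(C)=C/[Al](C)C | intermediate
7 | methyl (3S,6E)-7-iodo-6-methyl-3-(propan-2-yl)-3-[(triethylsilyl)oxy]hept-6-enoate | COC(=O)C[C@](O[Si](CC)(CC)CC)(C(C)C)CC/C(C)=C/I | intermediate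
8 | 4,4,5,5-tetramethyl-2-[(1E)-prop-1-en-1-yl]-1,3,2-dioxaborolane | C/C=C/B1OC(C)(C)C(C)(C)O1 | starting material
9 | methyl (3S,6E,8E)-6-methyl-3-(propan-2-yl)-3-[(triethylsilyl)oxy]deca-6,8-dienoate | COC(=O)C[C@](O[Si](CC)(CC)CC)(C(C)C)CC/C(C)=C/C=C/C | intermediate
10 | chloroiodomethane | ClCI | starting material
11 | lithium hemiketal, lithium (4S,7E,9E)-1-chloro-2-methoxy-7-methyl-4-(propan-2-yl)-4-[(triethylsilyl)oxy]undeca-7,9-dien-2-olate | [Li+].COC([O-])(CCl)C[C@](O[Si](CC)(CC)CC)(C(C)C)CC/C(C)=C/C=C/C | intermediate
12 | (4S,7E,9E)-1-chloro-7-methyl-4-(propan-2-yl)-4-[(triethylsilyl)oxy]undeca-7,9-dien-2-one | ClCC(=O)C[C@](O[Si](CC)(CC)CC)(C(C)C)CC/C(C)=C/C=C/C | intermediate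
13 | oxyallyl cation spanning C5–C6–C7, tether cis to oxygen | [CH2+]/C([O-])=C/[C@](O[Si](CC)(CC)CC)(C(C)C)CC/C(C)=C/C=C/C | intermediate
14 | trans-fused bicyclic ketone (C6 ketone; C9=C10; C1 methyl trans to H5; C4 triethylsilyloxy cis to C6; C8 methyl cis to H5) | C1=C[C@@]2(C)CC[C@@](O[Si](CC)(CC)CC)(C(C)C)[C@@H]2C(=O)C[C@H]1C | intermediate
15 | organoborane, idealised monomer (boron on C9 cis to H5; C6 boryl ether) | B[C@H]1C[C@@]2(C)CC[C@@](O[Si](CC)(CC)CC)(C(C)C)[C@@H]2[C@H](OB)C[C@H]1C | intermediate
16 | C6,C9-diol (C9 hydroxyl cis to H5; C6 hydroxyl cis to the C1 methyl as the expected epimer) | O[C@H]1C[C@@]2(C)CC[C@@](O[Si](CC)(CC)CC)(C(C)C)[C@@H]2[C@H](O)C[C@H]1C | intermediate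
17 | C9 monoacetate of 16 | CC(=O)O[C@H]1C[C@@]2(C)CC[C@@](O[Si](CC)(CC)CC)(C(C)C)[C@@H]2[C@H](O)C[C@H]1C | intermediate
18 | C6 ketone carrying the C9 acetate (C8 methyl cis to the acetoxy group) | CC(=O)O[C@H]1C[C@@]2(C)CC[C@@](O[Si](CC)(CC)CC)(C(C)C)[C@@H]2C(=O)C[C@H]1C | intermediate
19 | trimethylsilyl enol ether of 18 (C6=C7) | CC(=O)O[C@H]1C[C@@]2(C)CC[C@@](O[Si](CC)(CC)CC)(C(C)C)[C@@H]2C(O[Si](C)(C)C)=C[C@H]1C | intermediate
20 | enone (C6 ketone; C7=C8; C9 acetate; C4 triethylsilyl ether) | CC(=O)O[C@H]1C[C@@]2(C)CC[C@@](O[Si](CC)(CC)CC)(C(C)C)[C@@H]2C(=O)C=C1C | intermediate
21 | hydroxy enone (C4 hydroxyl; C6 ketone; C7=C8; C9 acetate) | CC(=O)O[C@H]1C[C@@]2(C)CC[C@@](O)(C(C)C)[C@@H]2C(=O)C=C1C | intermediate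
22 | C4,C6-diol C9-acetate (C6 hydroxyl anti to the C4 hydroxyl, cis to the C9 acetate) | CC(=O)O[C@H]1C[C@@]2(C)CC[C@@](O)(C(C)C)[C@@H]2[C@@H](O)C=C1C | intermediate
23 | 4-hydroxybenzoic acid | OC(=O)c1ccc(O)cc1 | starting material
24 | tert-butyldimethylsilyl 4-[(tert-butyldimethylsilyl)oxy]benzoate | CC(C)(C)[Si](C)(C)Oc1ccc(cc1)C(=O)O[Si](C)(C)C(C)(C)C | intermediate
25 | 4-[(tert-butyldimethylsilyl)oxy]benzoic acid | CC(C)(C)[Si](C)(C)Oc1ccc(cc1)C(O)=O | intermediate
26 | mixed anhydride of 25 with 2,4,6-trichlorobenzoic acid | CC(C)(C)[Si](C)(C)Oc1ccc(cc1)C(=O)OC(=O)c1c(Cl)cc(Cl)cc1Cl | intermediate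
27 | silyl-protected diester (C6 4-[(tert-butyldimethylsilyl)oxy]benzoate; C9 acetate; C4 hydroxyl) | CC(=O)O[C@H]1C[C@@]2(C)CC[C@@](O)(C(C)C)[C@@H]2[C@@H](OC(=O)c2ccc(O[Si](C)(C)C(C)(C)C)cc2)C=C1C | intermediate
28 | (3R,3aS,4S,7S,8aR)-7-(acetyloxy)-3-hydroxy-6,8a-dimethyl-3-(propan-2-yl)-1,2,3,3a,4,7,8,8a-octahydroazulen-4-yl 4-hydroxybenzoate | CC(=O)O[C@H]1C[C@@]2(C)CC[C@@](O)(C(C)C)[C@@H]2[C@@H](OC(=O)c2ccc(O)cc2)C=C1C | target

## Step count and least certain steps

Total: 17 steps. Longest linear sequence: 16 steps (steps 1–14, 16 and 17); step 15 is a one-step side branch.

**Step 8 (key step).** The chloride sits on a primary carbon, so substitution by solvent or base and Favorskii-type contraction compete with ionisation. The compact transition state may also compete with the extended one, so that the ring fusion is set with poor selectivity, and C4 may discriminate the cation faces only weakly because both of its free substituents are large. Fallback: set out from 12 and accept the cycloadduct mixture. The cis-fused C5 epimer F1 is separated and equilibrated at C5 under mild base (DBU, toluene, 25 °C; a stronger base would risk β-elimination of the silyloxy group), which returns material to the route at 14. This places the ring fusion under thermodynamic control, with C6 moving to the side of ring A opposite the isopropyl group, though that preference is itself not assured.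

**Step 4 (and, with it, step 5).** The amide base also deprotonates the ester, and on any warming the enolate may expel the β-silyloxy group. In step 5 the aluminium reagent may attack the ester carbonyl. Fallback: set out from 3 and bypass steps 3–6 by a Wittig olefination of the ketone. (E)-1-Bromobut-2-ene and PPh3 give (2E)-but-2-en-1-yl(triphenyl)phosphonium bromide F2; NaN(SiMe3)2 converts it into the allylic ylide F3, which reacts with the ketone of 3 in THF (−78 → 25 °C) and leaves the ester alone. This gives 9 together with its 6Z isomer F4, to be separated on AgNO3-impregnated silica, and rejoins the route at 9. The price is loss of geometric control at C1=C10.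

**Step 9.** Hydroboration may take place from the face of the C1 methyl, or place boron on C10. The regioisomer can only be removed by chromatography, but the face problem has a remedy. Fallback: set out from 14; if the C9-epimeric diol F5 is the main product, Mitsunobu reaction with acetic acid (PPh3, DIAD, THF, 0 °C) at the accessible C9 hydroxyl inverts it and installs the acetate in the same operation, rejoining the route at 17 and replacing step 10.

**Step 12.** Zerovalent palladium formed during the oxidation may ionise the acetate once it has become allylic, or silyl enol ether formation may stall at the hindered ketone. Fallback: set out from 18 through 19. Treatment of 19 with PhSeCl (CH2Cl2, −78 °C) gives the C7 phenylselanyl ketone F6, and oxidation with H2O2/pyridine (0 °C) triggers selenoxide syn-elimination toward C8 (C7 can epimerise through the enol to reach the required syn arrangement), rejoining the route at 20.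

**Step 14.** The hindered tertiary hydroxyl may fail to exchange onto boron, so that reduction is slow or occurs by external attack with the opposite facial sense. Fallback: set out from 21. Luche reduction (NaBH4, CeCl3·7H2O, MeOH, −78 °C) should give the C6-epimeric allylic alcohol F7 by attack anti to C1. Mitsunobu esterification of F7 with 25 (PPh3, DIAD, toluene, 0 → 25 °C) then forms the C6 ester with inversion and rejoins the route at 27, replacing steps 14 and 16. Displacement at this hindered allylic carbon is itself demanding.

## Further compounds

F1 | step 8 | cis-fused C5 epimer of 14 | C1=C[C@@]2(C)CC[C@@](O[Si](CC)(CC)CC)(C(C)C)[C@H]2C(=O)C[C@H]1C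
F2 | step 4 | (2E)-but-2-en-1-yl(triphenyl)phosphonium bromide | C/C=C/C[P+](c1ccccc1)(c1ccccc1)c1ccccc1.[Br-]
F3 | step 4 | (2E)-but-2-en-1-ylidene(triphenyl)-λ5-phosphane (allylic ylide) | C/C=C/C=P(c1ccccc1)(c1ccccc1)c1ccccc1
F4 | step 4 | methyl (3S,6Z,8E)-6-methyl-3-(propan-2-yl)-3-[(triethylsilyl)oxy]deca-6,8-dienoate | COC(=O)C[C@](O[Si](CC)(CC)CC)(C(C)C)CC/C(C)=C\C=C\C
F5 | step 9 | C9 epimer of diol 16 | O[C@@H]1C[C@@]2(C)CC[C@@](O[Si](CC)(CC)CC)(C(C)C)[C@@H]2[C@H](O)C[C@H]1C
F6 | step 12 | C7 phenylselanyl derivative of ketone 18 | CC(=O)O[C@H]1C[C@@]2(C)CC[C@@](O[Si](CC)(CC)CC)(C(C)C)[C@@H]2C(=O)C([Se]c2ccccc2)[C@H]1C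
F7 | step 14 | C6 epimer of 22 | CC(=O)O[C@H]1C[C@@]2(C)CC[C@@](O)(C(C)C)[C@@H]2[C@H](O)C=C1C
A1 | alternative 1 | tert-butyl[(5-methoxy-2,3,4,7-tetrahydro-1H-inden-1-yl)oxy]dimethylsilane, configuration as in the SMILES | COC1=CCC2=C(C1)CC[C@@H]2O[Si](C)(C)C(C)(C)C
A2 | alternative 1 | ring-expanded bicyclic enone (C9 ketone; C7=C8 with C8 methyl; C1=C5 alkene; C4 tert-butyldimethylsilyl ether) | CC1=CCC2=C(CC1=O)CC[C@@H]2O[Si](C)(C)C(C)(C)C
A3 | alternative 2 | ring B 6,8-diene carbinol (C6=C7 and C8=C9; C4 hydroxyl; trans fusion) | CC1=CC[C@@]2(C)CC[C@@](O)(C(C)C)[C@@H]2C=C1
A4 | alternative 2 | C6,C9-endoperoxide with C7=C8 alkene | O3[C@H]1C[C@@]2(C)CC[C@@](O)(C(C)C)[C@@H]2[C@@H](O3)C=C1C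
A5 | alternative 3 | 3-methylcyclopent-2-en-1-one | CC1=CC(=O)CC1
A6 | alternative 3 | (2Z)-3-iodobut-2-enal | C/C(I)=C/C=O
A7 | alternative 3 | 2,3-trans aldol adduct (3-methyl-3-vinylcyclopentanone with C6 carbinol and Z vinyl iodide) | C=C[C@@]1(C)CCC(=O)[C@@H]1[C@@H](O)/C=C(C)\I
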